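## Retrosynthetic overview
1. The target is a (Z)-5-ylidene-3-methyltetronic acid. Disconnect the exocyclic C=C by aldol addition then E1cB dehydration between the lithiated 4-allyloxy-3-methylbutenolide and the chiral aldehyde **14**. The allyl ether is the enol protecting group and is removed last.
2. Aldehyde **14** comes from the alcohol **13**. **13** is made by B-alkyl Suzuki coupling of the (E)-vinyl iodide **10** with the 9-BBN adduct of the vinyl bis-furan **5**. The coupling is stereospecific, so it fixes the E-trisubstituted alkene.
3. Vinyl iodide **10** comes from Zr-catalysed methylalumination and iodination of the chiral alkynol **9**. **9** comes from an Evans alkylation of the propionyl oxazolidinone with 5-iodopentyne, which sets the only sp³ stereocentre (R).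
4. Vinyl bis-furan **5** comes from vinylation of 4-bromo-2-(3-furylmethyl)furan. That bromide comes from 3-furyllithium plus 4-bromofurfural and then ionic deoxygenation.
5. Ring formation: no ring is formed in the synthesis. Both furans and the butenolide come intact from commercial building blocks, and the last bond formed is the exocyclic ylidene C=C.

**Assumptions.** 3-Methyltetronic acid and 5-iodopent-1-yne are taken as commercial. The target is (R) at C–CH₃, (E) at the trisubstituted alkene and (Z) at the ylidene, as read from the SMILES.

## Route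

**Step 1**
Reactants: 1 (3-bromofuran); 2 (4-bromofuran-2-carbaldehyde)
Product: 3 ((4-bromofuran-2-yl)(furan-3-yl)methanol, racemic)
Conditions: n-BuLi, Et₂O, –78 °C, 20 min (gives 3-furyllithium); add 2, –78 °C, 30 min; aq. NH₄Cl
Reagents that add atoms: none
Why: Br/Li exchange gives 3-furyllithium, which adds to the aldehyde in a 1,2-addition. The new carbinol stereocentre is destroyed in the next step.

**Step 2**
Reactants: 3
Product: 4 (4-bromo-2-(furan-3-ylmethyl)furan)
Conditions: Et₃SiH (3 equiv), TFA (2 equiv), CH₂Cl₂, –20 °C, 15 min; quench with aq. NaHCO₃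
Reagents that add atoms: none
Why: Ionic hydrogenation works because the bis-heteroaryl carbinol ionises easily to a stabilised cation that Et₃SiH traps. Mild acid and short times limit furan oligomerisation.

**Step 3**
Reactants: 4
Product: 5 (2-(furan-3-ylmethyl)-4-vinylfuran)
Conditions: PdCl₂ (2 mol %), PPh₃ (6 mol %), Cs₂CO₃ (3 equiv), THF/H₂O 9:1, 85 °C, with BHT
Reagents that add atoms: potassium vinyltrifluoroborate, C=C[B-](F)(F)F.[K+]
Why: Suzuki–Miyaura coupling at the C4–Br bond installs the vinyl group. The product is used promptly because vinylfurans polymerise.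

**Step 4**
Reactants: 6 ((S)-4-benzyl-3-propionyloxazolidin-2-one); 7 (5-iodopent-1-yne)
Product: 8 ((S)-4-benzyl-3-[(R)-2-methylhept-6-ynoyl]oxazolidin-2-one)
Conditions: NaHMDS, THF, –78 °C, 45 min; add 7, –78 → –40 °C, 4 h
Reagents that add atoms: none
Why: This is an Evans asymmetric enolate alkylation. The chelated Z-sodium enolate is attacked on the face opposite the benzyl group of the (S)-auxiliary, giving the (R) methyl-bearing centre. The terminal alkyne is less acidic than the imide α-C–H, so it survives.

**Step 5**
Reactants: 8
Product: 9 ((R)-2-methylhept-6-yn-1-ol)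
Conditions: LiBH₄, Et₂O, H₂O (1 equiv), 0 °C, 2 h
Reagents that add atoms: none
Why: Reductive removal of the auxiliary gives the primary alcohol with no epimerisation, since there is no enolisable carbonyl left. The (S)-benzyloxazolidinone is recovered.

**Step 6**
Reactants: 9
Product: 10 ((R,E)-7-iodo-2,6-dimethylhept-6-en-1-ol)
Conditions: Me₃Al, Cp₂ZrCl₂ (cat.), CH₂Cl₂, 0 °C → rt, 6 h; then I₂, THF, –30 °C
Reagents that add atoms: trimethylaluminium, C[Al](C)C (adds CH₃); iodine, II (adds I)
Why: Negishi Zr-catalysed carboalumination is a syn-methylalumination of the terminal alkyne. Iodinolysis of the C–Al bond then gives the (E)-trisubstituted vinyl iodide, with I trans to the chain. The free OH is tolerated as an aluminium alkoxide.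

**Step 7**
Reactants: 11 (3-methyltetronic acid, 4-hydroxy-3-methylfuran-2(5H)-one)
Product: 12 (4-(allyloxy)-3-methylfuran-2(5H)-one)
Conditions: allyl alcohol (1.5 equiv), PPh₃, DIAD, THF, 0 °C → rt, 3 h
Reagents that add atoms: allyl alcohol, C=CCO (adds the allyl group)
Why: Mitsunobu O-alkylation of the acidic vinylogous acid is selective for O over C. The allyl ether can later be removed by Pd(0) under conditions that spare the furans.

**Step 8**
Reactants: 5; 10
Product: 13 ((R,E)-9-[5-(furan-3-ylmethyl)furan-3-yl]-2,6-dimethylnon-6-en-1-ol)
Conditions: 9-BBN (1.1 equiv), THF, rt, 3 h (hydroboration of 5); then add 10, Pd(dppf)Cl₂ (5 mol %), K₃PO₄ (aq.), THF/DMF, 60 °C, 12 h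
Reagents that add atoms: none
Why: Hydroboration of the vinyl group places boron at the terminal carbon. The B-alkyl Suzuki coupling then proceeds with retention of the vinyl-iodide geometry, giving the E-trisubstituted alkene. The C* stereocentre is untouched.

**Step 9**
Reactants: 13
Product: 14 ((R,E)-9-[5-(furan-3-ylmethyl)furan-3-yl]-2,6-dimethylnon-6-enal)
Conditions: Dess–Martin periodinane, NaHCO₃, CH₂Cl₂, 0 °C → rt, 1 h; use the crude aldehyde immediately
Reagents that add atoms: none
Why: Buffered Dess–Martin oxidation is neutral and does not touch the furans or the alkene. The buffer minimises epimerisation of the α-methyl aldehyde.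

**Step 10**
Reactants: 12; 14
Product: 15 (aldol adduct, 5-(1-hydroxyalkyl)-4-allyloxy-3-methylbutenolide, mixture of diastereomers at the new centres and (R) at C*)
Conditions: LDA (1.0 equiv rel. to 12), THF, –78 °C, 30 min; add 14, –78 °C, 1 h; aq. NH₄Cl
Reagents that add atoms: none
Why: LDA deprotonates the γ (C5) position to give the extended lithium dienolate. This adds to the aldehyde at C5 in a vinylogous aldol. The two new stereocentres are removed in the next step, so their configuration does not matter.

**Step 11**
Reactants: 15
Product: 16 ((Z)-5-ylidene-4-allyloxy-3-methylbutenolide)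
Conditions: MsCl, Et₃N, CH₂Cl₂, 0 °C, 1 h; then DBU (1.5 equiv), 0 °C → rt, 2 h
Reagents that add atoms: none (the mesylate is lost in the elimination)
Why: E1cB elimination through the acidic C5–H gives the thermodynamically preferred (Z)-ylidene, in which the chain is cis to the ring oxygen. This removes both new stereocentres while the remote (R) centre is retained.

**Step 12**
Reactants: 16
Product: 17 (target)
Conditions: Pd(PPh₃)₄ (5 mol %), morpholine (5 equiv), THF, rt, 30 min, in the dark; acidify to pH 3 with aq. KHSO₄; chromatograph with 1% AcOH in the eluent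
Reagents that add atoms: none (allyl is transferred to morpholine)
Why: Pd(0) ionises the allyl tetronate (Tsuji–Trost deallylation) under neutral conditions that leave the furans, the E-alkene and the Z-ylidene intact, giving the free enolic tetronic acid.

## Compound list
1 | 3-bromofuran | Brc1ccoc1 | starting material
2 | 4-bromofuran-2-carbaldehyde | O=Cc1cc(Br)co1 | starting material
3 | (4-bromofuran-2-yl)(furan-3-yl)methanol (racemic) | OC(c1cc(Br)co1)c1ccoc1 | intermediate
4 | 4-bromo-2-(furan-3-ylmethyl)furan | Brc1coc(Cc2ccoc2)c1 | intermediate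
5 | 2-(furan-3-ylmethyl)-4-vinylfuran | C=Cc1coc(Cc2ccoc2)c1 | intermediate
6 | (S)-4-benzyl-3-propionyloxazolidin-2-one | CCC(=O)N1[C@@H](Cc2ccccc2)COC1=O | starting material
7 | 5-iodopent-1-yne | C#CCCCI | starting material
8 | (S)-4-benzyl-3-[(R)-2-methylhept-6-ynoyl]oxazolidin-2-one | C#CCCC[C@@H](C)C(=O)N1[C@@H](Cc2ccccc2)COC1=O | intermediate
9 | (R)-2-methylhept-6-yn-1-ol | C#CCCC[C@@H](C)CO | intermediate
10 | (R,E)-7-iodo-2,6-dimethylhept-6-en-1-ol | I/C=C(C)/CCC[C@@H](C)CO | intermediate
11 | 3-methyltetronic acid (4-hydroxy-3-methylfuran-2(5H)-one) | CC1=C(O)COC1=O | starting material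
12 | 4-(allyloxy)-3-methylfuran-2(5H)-one | CC1=C(OCC=C)COC1=O | intermediate
13 | (R,E)-9-[5-(furan-3-ylmethyl)furan-3-yl]-2,6-dimethylnon-6-en-1-ol | OC[C@H](C)CCC/C(C)=C/CCc1coc(Cc2ccoc2)c1 | intermediate
14 | (R,E)-9-[5-(furan-3-ylmethyl)furan-3-yl]-2,6-dimethylnon-6-enal | O=C[C@H](C)CCC/C(C)=C/CCc1coc(Cc2ccoc2)c1 | intermediate
15 | aldol adduct (new carbinol and C5 centres unspecified) | CC1=C(OCC=C)C(C(O)[C@H](C)CCC/C(C)=C/CCc2coc(Cc3ccoc3)c2)OC1=O | intermediate
16 | (Z)-ylidene allyl ether | CC1=C(OCC=C)/C(=C/[C@H](C)CCC/C(C)=C/CCc2coc(Cc3ccoc3)c2)OC1=O | intermediate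
17 | target, CID54702820 | CC1=C(O)/C(=C/[C@H](C)CCC/C(C)=C/CCc2coc(Cc3ccoc3)c2)OC1=O | target

## Totals
- Total steps: 12.
- Longest linear sequence: 8 steps (1→2→3→8→9→10→11→12, or equivalently 4→5→6→8→9→10→11→12).

## Three steps most likely to fail
1. **Step 2 (deoxygenation of the bis-furyl carbinol).** The acid-sensitive furans may oligomerise under TFA.
   - Fallback: couple 3-furylmethylzinc bromide (from 3-(bromomethyl)furan, Zn, LiCl) with a 2-halo-4-bromofuran by C2-selective Negishi coupling. This replaces the carbinol route entirely.
2. **Step 8 (hydroboration and B-alkyl Suzuki with the vinylfuran and a free alcohol).** Vinylfuran instability or poor sp³–sp² coupling would lower the yield.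
   - Fallback: lithiate 4 and open ethylene oxide/BF₃ to give Ar–CH₂CH₂OH, then Appel iodination, then organozinc formation and Negishi coupling with vinyl iodide **10**.
3. **Step 10 (lithium aldol with the α-branched aldehyde).** Epimerisation at C* or low conversion is possible.
   - Fallback: use a base-free Lewis-acid vinylogous Mukaiyama aldol of 3-methyl-2,4-bis(TBSO)furan with **14**, then MsCl/DBU elimination and fluoride removal of the silyl group. This bypasses steps 7 and 12 and avoids strong base.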